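The two interflavan bonds are cut, so the top and bottom units come from (−)-epigallocatechin. Everything rests on building ring C of the middle unit by a formal [4+2] annulation. In one flask an ortho-fluoroaryllithium adds to an open-chain syn-3-hydroxy-2-(methoxymethoxy) aldehyde (C4–C4a). The C2 alkoxide then displaces fluoride at C8a (O1–C8a). The step exploits that C8a of ring A is meta to the C5 and C7 oxygens, so the Meisenheimer charge rests on C4a, C6 and C8. It also exploits that O1 never leaves C2, so the labile 2,3-cis pair set by allylboration survives. The C4 hydroxyl created serves as leaving group for the 4β→8 coupling.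

Key step: step 8

Assumption: flavan numbering (O1, C2–C4, C4a, C5–C8, C8a) is used for every unit, open-chain precursors included, and compounds 8, 9 and 19 are taken as catalogue compounds.

Step 1
Reactants: 1 (−)-epigallocatechin
Product: 2 5,7,3',4',5'-penta-O-benzyl-(−)-epigallocatechin (3-OH free)
Conditions: BnBr (5.5 equiv), K2CO3, DMF, argon, 0 °C to rt
Reagents that add atoms: benzyl bromide, BrCc1ccccc1
Why: Williamson etherification in which carbonate deprotonates only the five phenols, so the secondary 3-OH stays free and C2 and C3 are not touched.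

Step 2
Reactants: 2 5,7,3',4',5'-penta-O-benzyl-(−)-epigallocatechin
Product: 3 3,5,7,3',4',5'-hexa-O-benzyl-(−)-epigallocatechin
Conditions: NaH, BnBr, DMF, 0 °C to rt
Reagents that add atoms: benzyl bromide, BrCc1ccccc1
Why: Williamson etherification of the remaining secondary alkoxide; with no free phenol left, the base-induced ring opening that would epimerise C2 is shut off.

Step 3
Reactants: 3 3,5,7,3',4',5'-hexa-O-benzyl-(−)-epigallocatechin
Product: 4 4β-(2-ethoxyethoxy)-3,5,7,3',4',5'-hexa-O-benzyl-(−)-epigallocatechin (2,3-cis-3,4-trans)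
Conditions: DDQ, 2-ethoxyethanol, CH2Cl2, rt
Reagents that add atoms: 2-ethoxyethanol, CCOCCO
Why: DDQ benzylic oxidation: hydride abstraction at C4 gives the cation stabilised by the C5 and C7 ethers of ring A, and the alcohol should trap it on the β face, anti to the axial 3-OBn group.

Step 4
Reactants: 5 1,3,5-trifluorobenzene
Product: 6 1,3-bis(benzyloxy)-5-fluorobenzene
Conditions: BnOH (2.1 equiv), NaH, NMP, 0 to 90 °C
Reagents that add atoms: benzyl alcohol, OCc1ccccc1
Why: Twofold SNAr in which each benzyloxy group introduced slows the next substitution, so two equivalents of alkoxide should stop at the monofluoride.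

Step 5
Reactants: 6 1,3-bis(benzyloxy)-5-fluorobenzene
Product: 7 1,5-bis(benzyloxy)-3-fluoro-2-iodobenzene
Conditions: NIS, TFA (cat.), MeCN, 0 °C
Reagents that add atoms: N-iodosuccinimide, O=C1CCC(=O)N1I
Why: Electrophilic aromatic iodination: the position flanked by the small fluorine (ortho to one ether, para to the other) is as activated as the one between the two benzyloxy groups but far less hindered.

Step 6
Reactants: 8 3,4,5-tris(benzyloxy)benzaldehyde, 9 allyl methoxymethyl ether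
Product: 12 (1R,2R)-2-(methoxymethoxy)-1-[3,4,5-tris(benzyloxy)phenyl]but-3-en-1-ol (syn), via allyllithium 10 (not isolated), via allylborane 11 (not isolated)
Conditions: 9, s-BuLi, THF, −78 °C; (−)-Ipc2BOMe; BF3·OEt2; 8, −78 °C; then NaOH, H2O2
Reagents that add atoms: none
Why: Brown alkoxyallylboration through a closed Zimmerman–Traxler chair: the Z geometry of 11 becomes the syn relationship, and the isopinocampheyl groups derived from (+)-α-pinene direct attack to the Si face of 8, which should set C2 and C3 of the middle unit.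

Step 7
Reactants: 12 (1R,2R)-2-(methoxymethoxy)-1-[3,4,5-tris(benzyloxy)phenyl]but-3-en-1-ol
Product: 13 (2S,3R)-3-hydroxy-2-(methoxymethoxy)-3-[3,4,5-tris(benzyloxy)phenyl]propanal
Conditions: OsO4 (cat.), NaIO4, 2,6-lutidine, dioxane–H2O, rt
Reagents that add atoms: osmium tetroxide, O=[Os](=O)(=O)=O (delivers the oxygen); sodium periodate, [Na+].[O-]I(=O)(=O)=O (restores it)
Why: Lemieux–Johnson cleavage: the terminal alkene is the only site for OsO4, the carbinol has no free vicinal hydroxyl for periodate to cut, and the lutidine buffer protects the α-stereocentre.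

Step 8
Reactants: 7 1,5-bis(benzyloxy)-3-fluoro-2-iodobenzene, 13 (2S,3R)-3-hydroxy-2-(methoxymethoxy)-3-[3,4,5-tris(benzyloxy)phenyl]propanal
Product: 16 (2R,3R)-5,7-bis(benzyloxy)-3-(methoxymethoxy)-2-[3,4,5-tris(benzyloxy)phenyl]chroman-4-ol (2,3-cis; both C4 epimers), via aryllithium 14 (not isolated), via dilithium dialkoxide 15 (not isolated)
Conditions: 7 (2.1 equiv), t-BuLi (4.2 equiv), THF, −78 °C; 13, −78 °C; then KOt-Bu, DMPU, −78 to 50 °C; aq NH4Cl
Reagents that add atoms: none
Why: Iodine–lithium exchange turns 7 into aryllithium 14; one equivalent takes the C2–OH proton of 13, a second adds to the aldehyde carbon (C4–C4a bond) to give dialkoxide 15, and after lithium-to-potassium exchange in DMPU the C2 alkoxide adds to C8a and expels fluoride through a Meisenheimer adduct (O1–C8a bond). The closest known reaction types are the 1,2-addition of ortho-fluoroaryllithiums to aldehydes below the temperature of benzyne formation and the intramolecular SNAr pyran closure of alkoxides on 3,5-dialkoxyfluorobenzenes, here run in the same flask. Ring C closes as a six-membered ring by ipso addition–elimination (formally 6-exo-trig), which is favoured because C8a is meta to both benzyloxy groups, so these help inductively and never carry the negative charge. The only new stereocentre, C4, is formed without control and both epimers are taken on, since C4 is ionised in step 9; C2 and C3 keep the configuration of step 6 because no bond to either carbon is made or broken. The step needs oxygen selectivity: O3 is locked as a MOM acetal that cannot migrate, so no dihydrobenzofuran can form, and the C4 alkoxide could only close a four-membered ring. It also needs the aldehyde to be consumed before retro-aldol cleavage, which the fast addition at −78 °C should secure.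

Step 9
Reactants: 16 (2R,3R)-5,7-bis(benzyloxy)-3-(methoxymethoxy)-2-[3,4,5-tris(benzyloxy)phenyl]chroman-4-ol, 3 3,5,7,3',4',5'-hexa-O-benzyl-(−)-epigallocatechin
Product: 17 3-O-methoxymethyl-penta-O-benzyl-epigallocatechin-(4β→8)-hexa-O-benzyl-epigallocatechin
Conditions: 3 (3 equiv), TMSOTf (cat.), 4 Å MS, CH2Cl2, −78 °C
Reagents that add atoms: none
Why: Friedel–Crafts-type flavan coupling: both C4 epimers ionise to one cation, C8 of 3 (its most nucleophilic and least hindered position) should attack on the β face anti to the axial 3-OMOM group to set C4 as 3,4-trans, and the excess of 3 suppresses self-condensation.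

Step 10
Reactants: 17 3-O-methoxymethyl-penta-O-benzyl-epigallocatechin-(4β→8)-hexa-O-benzyl-epigallocatechin
Product: 18 penta-O-benzyl-epigallocatechin-(4β→8)-hexa-O-benzyl-epigallocatechin (upper 3-OH free)
Conditions: TMSOTf, 2,2'-bipyridyl, CH2Cl2, 0 °C to rt; then H2O; aq NaHCO3
Reagents that add atoms: none
Why: Acetal cleavage by a silyl triflate buffered with bipyridyl; the medium stays non-acidic, so the interflavan bond and the benzyl ethers should survive and no stereocentre is touched.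

Step 11
Reactants: 18 penta-O-benzyl-epigallocatechin-(4β→8)-hexa-O-benzyl-epigallocatechin, 19 3,4,5-tris(benzyloxy)benzoic acid
Product: 20 octa-O-benzyl-epigallocatechin 3-O-gallate-(4β→8)-hexa-O-benzyl-epigallocatechin
Conditions: 19 (3 equiv), DCC, DMAP, CH2Cl2, rt
Reagents that add atoms: none
Why: Steglich esterification of the only free hydroxyl in the molecule, with retention at C3 because only the O–H bond is broken.

Step 12
Reactants: 20 octa-O-benzyl-epigallocatechin 3-O-gallate-(4β→8)-hexa-O-benzyl-epigallocatechin, 4 4β-(2-ethoxyethoxy)-3,5,7,3',4',5'-hexa-O-benzyl-(−)-epigallocatechin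
Product: 21 eicosa-O-benzyl epigallocatechin-(4β→8)-epigallocatechin 3-O-gallate-(4β→8)-epigallocatechin
Conditions: TMSOTf (cat.), CH2Cl2, −78 to −40 °C, slow addition of 4 to 20
Reagents that add atoms: none
Why: Friedel–Crafts-type flavan coupling: the C4 cation from 4 should be attacked by C8 of ring A of the upper unit of 20, the only unsubstituted C8 position left, on the β face anti to the 3-OBn group, which sets C4 of the top unit.

Step 13
Reactants: 21 eicosa-O-benzyl epigallocatechin-(4β→8)-epigallocatechin 3-O-gallate-(4β→8)-epigallocatechin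
Product: 22 epigallocatechin-(4β→8)-epigallocatechin 3-O-gallate-(4β→8)-epigallocatechin
Conditions: H2 (1 atm), Pd(OH)2/C, THF–MeOH–H2O, rt
Reagents that add atoms: none
Why: Global hydrogenolysis of all twenty benzyl ethers under neutral conditions, which leaves the gallate ester, the interflavan bonds and all eight stereocentres untouched.

Compound list
1 | (−)-epigallocatechin | Oc1cc(O)c2c(c1)O[C@H](c1cc(O)c(O)c(O)c1)[C@H](O)C2 | starting material
2 | 5,7,3',4',5'-penta-O-benzyl-(−)-epigallocatechin | c1(OCc6ccccc6)cc(OCc6ccccc6)c2c(c1)O[C@H](c5cc(OCc6ccccc6)c(OCc6ccccc6)c(OCc6ccccc6)c5)[C@H](O)C2 | intermediate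
3 | 3,5,7,3',4',5'-hexa-O-benzyl-(−)-epigallocatechin | c1(OCc6ccccc6)cc(OCc6ccccc6)c2c(c1)O[C@H](c5cc(OCc6ccccc6)c(OCc6ccccc6)c(OCc6ccccc6)c5)[C@H](OCc6ccccc6)C2 | intermediate
4 | 4β-(2-ethoxyethoxy)-3,5,7,3',4',5'-hexa-O-benzyl-(−)-epigallocatechin | CCOCCO[C@H]2c1c(OCc6ccccc6)cc(OCc6ccccc6)cc1O[C@H](c5cc(OCc6ccccc6)c(OCc6ccccc6)c(OCc6ccccc6)c5)[C@@H]2OCc6ccccc6 | intermediate
5 | 1,3,5-trifluorobenzene | Fc1cc(F)cc(F)c1 | starting material
6 | 1,3-bis(benzyloxy)-5-fluorobenzene | Fc1cc(OCc2ccccc2)cc(OCc2ccccc2)c1 | intermediate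
7 | 1,5-bis(benzyloxy)-3-fluoro-2-iodobenzene | Fc1cc(OCc2ccccc2)cc(OCc2ccccc2)c1I | intermediate
8 | 3,4,5-tris(benzyloxy)benzaldehyde | O=Cc1cc(OCc2ccccc2)c(OCc2ccccc2)c(OCc2ccccc2)c1 | starting material
9 | allyl methoxymethyl ether | C=CCOCOC | starting material
10 | (Z)-3-(methoxymethoxy)allyllithium | [Li]C/C=C\OCOC | intermediate
11 | [(Z)-3-(methoxymethoxy)allyl]bis(isopinocampheyl)borane, Ipc from (+)-α-pinene | COCO/C=C\CB([C@@H]1C[C@@H]2C[C@H]([C@H]1C)C2(C)C)[C@@H]1C[C@@H]2C[C@H]([C@H]1C)C2(C)C | intermediate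
12 | (1R,2R)-2-(methoxymethoxy)-1-[3,4,5-tris(benzyloxy)phenyl]but-3-en-1-ol | O[C@H](c5cc(OCc6ccccc6)c(OCc6ccccc6)c(OCc6ccccc6)c5)[C@H](OCOC)C=C | intermediate
13 | (2S,3R)-3-hydroxy-2-(methoxymethoxy)-3-[3,4,5-tris(benzyloxy)phenyl]propanal | O[C@H](c5cc(OCc6ccccc6)c(OCc6ccccc6)c(OCc6ccccc6)c5)[C@H](OCOC)C=O | intermediate
14 | 2,4-bis(benzyloxy)-6-fluorophenyllithium | [Li]c1c(F)cc(OCc6ccccc6)cc1OCc6ccccc6 | intermediate
15 | dilithium C2,C4-dialkoxide of the open-chain 1-(2,4-bis(benzyloxy)-6-fluorophenyl)-2-(methoxymethoxy)-3-[3,4,5-tris(benzyloxy)phenyl]propane-1,3-diol (C2 and C3 as in 13; C4 epimers) | [Li]O[C@H](c5cc(OCc6ccccc6)c(OCc6ccccc6)c(OCc6ccccc6)c5)[C@H](OCOC)C(O[Li])c1c(F)cc(OCc6ccccc6)cc1OCc6ccccc6 | intermediate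
16 | (2R,3R)-5,7-bis(benzyloxy)-3-(methoxymethoxy)-2-[3,4,5-tris(benzyloxy)phenyl]chroman-4-ol (C4 epimers) | c1(OCc6ccccc6)cc(OCc6ccccc6)c2c(c1)O[C@H](c5cc(OCc6ccccc6)c(OCc6ccccc6)c(OCc6ccccc6)c5)[C@H](OCOC)C2O | intermediate
17 | 3-O-methoxymethyl-penta-O-benzyl-epigallocatechin-(4β→8)-hexa-O-benzyl-epigallocatechin | COCO[C@@H]1[C@@H](c3c(OCc6ccccc6)cc(OCc6ccccc6)c4c3O[C@H](c5cc(OCc6ccccc6)c(OCc6ccccc6)c(OCc6ccccc6)c5)[C@H](OCc6ccccc6)C4)c2c(OCc6ccccc6)cc(OCc6ccccc6)cc2O[C@@H]1c5cc(OCc6ccccc6)c(OCc6ccccc6)c(OCc6ccccc6)c5 | intermediate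
18 | penta-O-benzyl-epigallocatechin-(4β→8)-hexa-O-benzyl-epigallocatechin (upper 3-OH free) | O[C@@H]1[C@@H](c3c(OCc6ccccc6)cc(OCc6ccccc6)c4c3O[C@H](c5cc(OCc6ccccc6)c(OCc6ccccc6)c(OCc6ccccc6)c5)[C@H](OCc6ccccc6)C4)c2c(OCc6ccccc6)cc(OCc6ccccc6)cc2O[C@@H]1c5cc(OCc6ccccc6)c(OCc6ccccc6)c(OCc6ccccc6)c5 | intermediate
19 | 3,4,5-tris(benzyloxy)benzoic acid | OC(=O)c1cc(OCc2ccccc2)c(OCc2ccccc2)c(OCc2ccccc2)c1 | starting material
20 | octa-O-benzyl-epigallocatechin 3-O-gallate-(4β→8)-hexa-O-benzyl-epigallocatechin | O=C(O[C@@H]1[C@@H](c3c(OCc6ccccc6)cc(OCc6ccccc6)c4c3O[C@H](c5cc(OCc6ccccc6)c(OCc6ccccc6)c(OCc6ccccc6)c5)[C@H](OCc6ccccc6)C4)c2c(OCc6ccccc6)cc(OCc6ccccc6)cc2O[C@@H]1c5cc(OCc6ccccc6)c(OCc6ccccc6)c(OCc6ccccc6)c5)c5cc(OCc6ccccc6)c(OCc6ccccc6)c(OCc6ccccc6)c5 | intermediate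
21 | eicosa-O-benzyl epigallocatechin-(4β→8)-epigallocatechin 3-O-gallate-(4β→8)-epigallocatechin | O=C(O[C@@H]1[C@@H](c3c(OCc6ccccc6)cc(OCc6ccccc6)c4c3O[C@H](c5cc(OCc6ccccc6)c(OCc6ccccc6)c(OCc6ccccc6)c5)[C@H](OCc6ccccc6)C4)c2c(OCc6ccccc6)cc(OCc6ccccc6)c([C@H]8c7c(OCc6ccccc6)cc(OCc6ccccc6)cc7O[C@H](c5cc(OCc6ccccc6)c(OCc6ccccc6)c(OCc6ccccc6)c5)[C@@H]8OCc6ccccc6)c2O[C@@H]1c5cc(OCc6ccccc6)c(OCc6ccccc6)c(OCc6ccccc6)c5)c5cc(OCc6ccccc6)c(OCc6ccccc6)c(OCc6ccccc6)c5 | intermediate
22 | epigallocatechin-(4β→8)-epigallocatechin 3-O-gallate-(4β→8)-epigallocatechin (CNP0278699.1) | O=C(O[C@@H]1[C@@H](c2c(O)cc(O)c3c2O[C@H](c2cc(O)c(O)c(O)c2)[C@H](O)C3)c2c(O)cc(O)c([C@H]3c4c(O)cc(O)cc4O[C@H](c4cc(O)c(O)c(O)c4)[C@@H]3O)c2O[C@@H]1c1cc(O)c(O)c(O)c1)c1cc(O)c(O)c(O)c1 | target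

Total step count: 13. Longest linear sequence: 8 steps (steps 6, 7, 8, 9, 10, 11, 12 and 13, counted from 8; the branch from 5 through steps 4 and 5 is equally long).

Steps most likely to fail

**Step 8.**
- Risk: the hydroxy aldehyde may suffer retro-aldol cleavage or α-epimerisation under the excess organolithium. The aryllithium may lose LiF to a benzyne on warming. The doubly charged intermediate may displace fluoride too slowly.
- Fallback: the domino is uncoupled and the second negative charge is removed.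
  - From 7 and 13 the addition alone is run and quenched at −78 °C to give the open-chain fluoro diol F1.
  - PPTS in MeOH exchanges only the doubly activated C4 hydroxyl by SN1 solvolysis, giving the C4 methyl ether F2.
  - KH and 18-crown-6 in DMF then close the mono-alkoxide by SNAr to the 4-methoxyflavan F3.
  - F3 replaces 16 as the electrophile of step 9, so the fallback comes back to the route at 17.

**Step 9.**
- Risk: the cation may be captured by C8 of a second molecule of 16 (self-condensation). The Lewis acid may attack the MOM acetal. Part of the attack may go to C6 of 3.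
- Fallback: the hard oxygen leaving group is exchanged for a soft one that is activated on another principle.
  - From 16, a large excess of benzyl mercaptan with catalytic acetic acid intercepts the cation to give the 4β-benzylthio ether F4.
  - AgBF4 in THF–CH2Cl2 at 0 °C then activates sulfur alone, releases the cation slowly in the presence of 3 and leaves the acetal alone.
  - This comes back to the route at 17.

**Step 12.**
- Risk: the electrophile may oligomerise through its own free C8. The cation may spread over C6 positions of the hindered nucleophile. The reaction may continue beyond the trimer.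
- Fallback: the electrophile is capped so that it cannot act as a nucleophile.
  - From 3, NBS in CH2Cl2 at low temperature gives the 8-bromide F5.
  - DDQ and 2-ethoxyethanol give the 8-bromo 4β-(2-ethoxyethoxy) electrophile F6.
  - Coupling with 20 under the conditions of step 12 gives the 8-bromo trimer F7.
  - Hydrogenolysis over Pd(OH)2/C with Et3N removes the bromine together with the benzyl groups, which comes back to the route at 22.

Further compounds
F1 | step 8 | open-chain fluoro diol, 1-(2,4-bis(benzyloxy)-6-fluorophenyl)-2-(methoxymethoxy)-3-[3,4,5-tris(benzyloxy)phenyl]propane-1,3-diol (C2 and C3 as in 13; C4 epimers) | O[C@H](c5cc(OCc6ccccc6)c(OCc6ccccc6)c(OCc6ccccc6)c5)[C@H](OCOC)C(O)c1c(F)cc(OCc6ccccc6)cc1OCc6ccccc6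
F2 | step 8 | C4 methyl ether of F1 (C4 epimers) | O[C@H](c5cc(OCc6ccccc6)c(OCc6ccccc6)c(OCc6ccccc6)c5)[C@H](OCOC)C(OC)c1c(F)cc(OCc6ccccc6)cc1OCc6ccccc6
F3 | step 8 | (2R,3R)-5,7-bis(benzyloxy)-4-methoxy-3-(methoxymethoxy)-2-[3,4,5-tris(benzyloxy)phenyl]chroman (C4 epimers) | c1(OCc6ccccc6)cc(OCc6ccccc6)c2c(c1)O[C@H](c5cc(OCc6ccccc6)c(OCc6ccccc6)c(OCc6ccccc6)c5)[C@H](OCOC)C2OC
F4 | step 9 | 4β-benzylthio-5,7-bis(benzyloxy)-3-(methoxymethoxy)-2-[3,4,5-tris(benzyloxy)phenyl]chroman (2,3-cis-3,4-trans) | S(Cc6ccccc6)[C@H]2c1c(OCc6ccccc6)cc(OCc6ccccc6)cc1O[C@H](c5cc(OCc6ccccc6)c(OCc6ccccc6)c(OCc6ccccc6)c5)[C@@H]2OCOC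
F5 | step 12 | 8-bromo-3,5,7,3',4',5'-hexa-O-benzyl-(−)-epigallocatechin | c1(OCc6ccccc6)cc(OCc6ccccc6)c2c(c1Br)O[C@H](c5cc(OCc6ccccc6)c(OCc6ccccc6)c(OCc6ccccc6)c5)[C@H](OCc6ccccc6)C2
F6 | step 12 | 8-bromo-4β-(2-ethoxyethoxy)-3,5,7,3',4',5'-hexa-O-benzyl-(−)-epigallocatechin | CCOCCO[C@H]2c1c(OCc6ccccc6)cc(OCc6ccccc6)c(Br)c1O[C@H](c5cc(OCc6ccccc6)c(OCc6ccccc6)c(OCc6ccccc6)c5)[C@@H]2OCc6ccccc6
F7 | step 12 | eicosa-O-benzyl trimer 21 carrying bromine at C8 of the top unit | O=C(O[C@@H]1[C@@H](c3c(OCc6ccccc6)cc(OCc6ccccc6)c4c3O[C@H](c5cc(OCc6ccccc6)c(OCc6ccccc6)c(OCc6ccccc6)c5)[C@H](OCc6ccccc6)C4)c2c(OCc6ccccc6)cc(OCc6ccccc6)c([C@H]8c7c(OCc6ccccc6)cc(OCc6ccccc6)c(Br)c7O[C@H](c5cc(OCc6ccccc6)c(OCc6ccccc6)c(OCc6ccccc6)c5)[C@@H]8OCc6ccccc6)c2O[C@@H]1c5cc(OCc6ccccc6)c(OCc6ccccc6)c(OCc6ccccc6)c5)c5cc(OCc6ccccc6)c(OCc6ccccc6)c(OCc6ccccc6)c5
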